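The constants used here were chosen freely.

The catalyst in this flask turns substrate and dissolved gas into target, but the gas must first cross into solution.

    gas phase ⇌ dissolved gas, rate k1*(csat - [dissolved gas]) (k1 = 2.1 /s, csat = 0.85 mM)
    catalyst + target ⇌ idle complex (K2 = 970 /M, k2 = 55 /M/s)
    substrate + dissolved gas + catalyst ⇌ catalyst + target (K3 = 650 /M, k3 = 8.0 × 10⁶ /M²/s)

substrate 10 mM; gas phase 0.85 mM (held); catalyst 5 mol%; time 2.5 s

1. amount of target and idle complex together at 2.5 s, in percent of the substrate charged
2. concentration of dissolved gas in solution at 2.5 s, in percent of saturation

In this flask step 3, the catalysed reaction of substrate with dissolved gas, relaxes at about 40.0 /s with substrate and catalyst as charged, much faster than the crossing's 2.1 /s, so I hold step 3 at equilibrium and take the crossing as the rate-limiting step. In step 2, the binding of target to catalyst as idle complex, free target's half-life with the catalyst as charged is 25.2 s, longer than the run of 2.5 s, so I leave step 2 aside.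

You can then solve this flask at both ends. At the start gas enters at 1.78 mM/s. At the far end, with step 2 aside, the solution stands at 0.85 mM, and equilibrium with the remaining substrate holds an amount X of target, 3.56 mM.

To join the ends, define the filling time τ as the gas taken up by the far end over the starting rate: 2.47 s. With one exponential, this flask has gone a fraction f of the way, one minus exp(−t/τ), which is 63.7 %. My reckoning therefore gives y, target and idle complex together in percent of the substrate charged, as 22.7 %, and sat, the dissolved gas in percent of saturation, as 63.7 %.

The forecast gives 25 % and 60 %, holding that step 3 “stays close to equilibrium”; its y is above mine and its sat below mine.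

The simulation gives 24.5 % and 59.5 %.

In this flask, free target's half-life toward idle complex at 2.50 s, by that forward step alone, is 30 s, long against the run of 2.5 s, while τ is about as long as the run, and my y lies 1.8 percentage points below the simulated one. In the neighbouring flask with 4.0 mM of substrate, at the same loading of 5 mol% and the same time, X is 1.42 mM and τ shortens to 1.27 s, so I reckon y = 30.5 %, and that flask gives 30.8 %.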